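The ratio to carry is target over the three products together, the selectivity for target, and it is what the row below asks for at 15 h.

| setting | north | north-east | west | alder | cedar | oak | elm | birch |
|---|---|---|---|---|---|---|---|---|
| substrate | 0.033 M | 0.25 M | 2.8 M | 0.030 M | 0.10 M | 0.30 M | 1.0 M | 2.5 M |
| coupling partner | 0.15 M | 0.15 M | 0.15 M | 0.150 M | 0.150 M | 0.150 M | 0.150 M | 0.150 M |
| remark | run made earlier | run made earlier | run made earlier |  |  |  |  |  |
| time |  |  |  | 15 h | 15 h | 15 h | 15 h | 15 h |

| run | time / h | target / % | isomer of the product / % | second isomer / % |
|---|---|---|---|---|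
| north | 2.50 | 0 | 2 | 11 |
| north | 5.00 | 2 | 7 | 19 |
| north | 8.00 | 6 | 6 | 22 |
| north | 10.0 | 10 | 7 | 22 |
| north-east | 1.33 | 3 | 3 | 5 |
| north-east | 4.00 | 3 | 7 | 11 |
| north-east | 6.00 | 3 | 3 | 19 |
| north-east | 10.0 | 6 | 4 | 17 |
| west | 1.33 | 2 | 2 | 2 |
| west | 4.00 | 2 | 4 | 3 |
| west | 6.00 | 0 | 0 | 3 |
| west | 10.0 | 1 | 0 | 3 |

(scatter of a reading: 2 percentage points)

- the numbers in the tables scatter by 2 percentage points (one standard deviation)
- "hardly changes" means that all values lie within two and a half points (for a concentration: within two and a half percent of the largest)

- share of target in all that became target or isomer of the product or second isomer for alder, cedar, oak, elm, birch, in this order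
- the shape of the row from first to last (rises, then falls / hardly changes / falls all the way / falls, then rises / rises all the way)

One reading is noisy, so sums serve better. The three products sum to 114 % in the north run, 84.0 % in the north-east run and 22.0 % in the west run. Target's shares of these sums are 15.8 %, 17.9 % and 22.7 %. The west share carries a scatter of 18 percentage points, more than its gap of 6.9 points to the north share, so the readings show no trend with charge. Weighted together they give 17.3 %. This pooled share, target summed over the three runs divided by the three products so summed, has a scatter near 3.1 points. My reckoning is therefore a flat row, each point at 17.3 %, which is the shape "hardly changes".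

The weak link is time: the pool mixes hours, and the north readings of target go from 0 % at 2.50 h to 10 % at 10.0 h, each with its scatter of 2 points. Splitting the readings tests this. The first two of each run hold 88.0 % of product at a share of 13.6 %, and the later ones give 19.7 %. That gap is less than its scatter of 6.7 points, so the pool stands.

The forecast differs from this reckoning: 37 %, 31 %, 25 %, 22 %, 20 %, a row that falls all the way, on the view that “target comes late, probably by a slow follow-on step”.

The flask gives 13.8 %, 13.7 %, 13.3 %, 12.6 %, 12.3 %: the row hardly changes.

    substrate + coupling partner ⇌ target (K = 4.10 M⁻¹, k = 0.00216 M⁻¹ min⁻¹)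
    substrate + coupling partner → isomer of the product (k = 0.00223 M⁻¹ min⁻¹)
    substrate + coupling partner → second isomer (k = 0.00764 M⁻¹ min⁻¹)
    2 coupling partner → homo dimer (k = 0.0155 M⁻¹ min⁻¹)

In alder, target stands at 5.97 % after 15.0 h and 0.634 % after 150 h. The pooled share times alder's products at 15.0 h gives 7.49 % of target, and the flask holds 5.97 %. The same product for birch gives 0.960 %, and birch holds 0.686 %.

All runs are simulated with constants of no real substance; noise was put on by code.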